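**Retrosynthetic overview**
1. The target is methyl (−)-shikimate carrying three different esters. The cyclohexene ring and its three stereocentres come intact from (−)-shikimic acid, and the two side-chain stereocentres come from the enantiopure acids.
2. The disconnections are the three acyl C–O bonds, cut in the reverse order of installation: O3–acetyl (last), O4–(R)-2-methylbutanoyl (key step, catalyst-controlled choice of O4 over O3 within the cis-3,4-diol), O5–(S)-3-methylpentanoyl (boronate-directed), then the methyl ester.
3. No carbocycle is built. The only rings formed are a transient phenylboronate across O3/O4 (step 2) and a catalytic borinate across O3/O4 (step 3), in that order, and both are opened again.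

Assumption: (R)-2-methylbutanoic acid and (S)-3-methylpentanoic acid are bought as single enantiomers (≥98% ee). Names use shikimate numbering (C1 bears the ester, O3 is allylic), and every ring stereocentre keeps the spatial arrangement of (−)-shikimic acid throughout.

**Route**

Step 1
Reactants: 1 (−)-shikimic acid
Product: 2 methyl (−)-shikimate
Conditions: MeOH, (1S)-(+)-10-camphorsulfonic acid (5 mol%), reflux, 12 h
Reagents that add atoms: methanol, CO
Why: Fischer esterification under mild sulfonic acid catalysis converts only the carboxylic acid, so the three carbinol stereocentres of shikimic acid (3R,4S,5R) are untouched and carried through the route.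

Step 2
Reactants: 2 methyl (−)-shikimate; 3 phenylboronic acid; 4 (S)-3-methylpentanoic acid
Product: 7 methyl 5-O-[(3S)-3-methylpentanoyl]shikimate, via 3,4-O-phenylboronate 5 (not isolated), via 5-O-acyl 3,4-O-phenylboronate 6 (not isolated)
Conditions: 3 (1.05 equiv), PhMe, reflux, Dean–Stark, evaporate; then 4, iPrN=C=NiPr, 4-(dimethylamino)pyridine (10 mol%), CH2Cl2, 0 °C to rt; then aq. citric acid wash, pinacol, EtOAc, rt
Reagents that add atoms: none
Why: Cyclic boronate ester formation strongly prefers the cis-3,4-diol over the trans-4,5-diol, so the Steglich esterification can only reach O5, and neutral transesterification of boron to pinacol then frees the diol without acyl migration; no stereocentre is formed and acid 4 has no α-stereocentre to lose.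

Step 3
Reactants: 7 methyl 5-O-[(3S)-3-methylpentanoyl]shikimate; 8 (R)-2-methylbutanoic acid
Product: 10 methyl 4-O-[(2R)-2-methylbutanoyl]-5-O-[(3S)-3-methylpentanoyl]shikimate, via (R)-2-methylbutanoyl chloride 9 (not isolated)
Conditions: 8 (1.25 equiv), Me2C=C(Cl)NMe2 (1.2 equiv), CH2Cl2, 0 °C to rt, 1 h; then 7, Ph2BOCH2CH2NH2 (10 mol%), iPr2NEt (1.5 equiv), MeCN, 0 °C, 4 h
Reagents that add atoms: 1-chloro-N,N,2-trimethylprop-1-en-1-amine (Ghosez reagent), CC(C)=C(Cl)N(C)C (its Cl goes into 9 only)
Why: Proposed new method: diarylborinic-acid-catalysed site-selective acylation, whose closest known form is the monoacylation of pyranoside cis-1,2-diols at the equatorial oxygen with simple achiral acyl chlorides, is carried over to a carbocyclic allylic cis-diol and an enantiopure α-branched acyl chloride; Ph2BOH released from the catalyst binds the cis-3,4-diol of 7 reversibly as an anionic tetracoordinate dioxaborolane whose oxygens are far more nucleophilic than a free hydroxyl, the equatorial O4 is more exposed than the pseudoaxial allylic O3 and so attacks 9 in the turnover-limiting step, the resulting O3 borinic ester is exchanged by the next diol, and acylation of the borinate at 0 °C should outrun ketene formation from 9 so that the (R) α-centre is kept, with no new stereocentre created.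

Step 4
Reactants: 10 methyl 4-O-[(2R)-2-methylbutanoyl]-5-O-[(3S)-3-methylpentanoyl]shikimate
Product: 11 methyl (3R,4S,5R)-3-acetoxy-4-[(2R)-2-methylbutanoyloxy]-5-[(3S)-3-methylpentanoyloxy]cyclohex-1-ene-1-carboxylate (CNP0188172.1)
Conditions: Ac2O (3 equiv), pyridine, 4-(dimethylamino)pyridine (5 mol%, added last), CH2Cl2, 0 °C to rt
Reagents that add atoms: acetic anhydride, CC(=O)OC(C)=O
Why: Steglich-type nucleophilic acyl-transfer catalysis acetylates the only remaining hydroxyl, and with excess Ac2O present before the catalyst is added the pseudoaxial 3-OH is capped faster than the neighbouring 4-ester can migrate; no stereocentre is touched.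

**Compound list**
1 | (−)-shikimic acid, (3R,4S,5R)-3,4,5-trihydroxycyclohex-1-ene-1-carboxylic acid | O[C@@H]1CC(C(=O)O)=C[C@@H](O)[C@H]1O | starting material
2 | methyl (−)-shikimate | O[C@@H]1CC(C(=O)OC)=C[C@@H](O)[C@H]1O | intermediate
3 | phenylboronic acid | OB(O)c1ccccc1 | starting material
4 | (S)-3-methylpentanoic acid | CC[C@H](C)CC(=O)O | starting material
5 | methyl shikimate 3,4-O-phenylboronate (2-phenyl-1,3,2-dioxaborolane across O3 and O4, 5-OH free) | O[C@@H]1CC(C(=O)OC)=C[C@@H](O2)[C@H]1OB2c1ccccc1 | intermediate
6 | methyl 5-O-[(3S)-3-methylpentanoyl]shikimate 3,4-O-phenylboronate | CC[C@H](C)CC(=O)O[C@@H]1CC(C(=O)OC)=C[C@@H](O2)[C@H]1OB2c1ccccc1 | intermediate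
7 | methyl 5-O-[(3S)-3-methylpentanoyl]shikimate (3-OH and 4-OH free) | CC[C@H](C)CC(=O)O[C@@H]1CC(C(=O)OC)=C[C@@H](O)[C@H]1O | intermediate
8 | (R)-2-methylbutanoic acid | CC[C@@H](C)C(=O)O | starting material
9 | (R)-2-methylbutanoyl chloride | CC[C@@H](C)C(=O)Cl | intermediate
10 | methyl 4-O-[(2R)-2-methylbutanoyl]-5-O-[(3S)-3-methylpentanoyl]shikimate (3-OH free) | CC[C@H](C)CC(=O)O[C@@H]1CC(C(=O)OC)=C[C@@H](O)[C@H]1OC(=O)[C@H](C)CC | intermediate
11 | methyl (3R,4S,5R)-3-acetoxy-4-[(2R)-2-methylbutanoyloxy]-5-[(3S)-3-methylpentanoyloxy]cyclohex-1-ene-1-carboxylate | CC[C@H](C)CC(=O)O[C@@H]1CC(C(=O)OC)=C[C@@H](OC(C)=O)[C@H]1OC(=O)[C@H](C)CC | target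

**Step count**
Total step count: 4. Longest linear sequence: 4 steps (1 → 2 → 7 → 10 → 11).

**Steps most likely to fail, with fallbacks**

Step 2 (one-flask boronate masking, O5 acylation, boron removal). The boronate may form incompletely or may not survive the carbodiimide coupling, giving mixtures of O-acyl isomers. The fallback masks the cis-diol with a covalent ketal instead and sets out from 2. Treatment of 2 with 2,2-dimethoxypropane and catalytic (1S)-(+)-10-camphorsulfonic acid in acetone at rt gives methyl 3,4-O-isopropylideneshikimate F1. Steglich esterification of its free 5-OH with 4 (iPrN=C=NiPr, 4-(dimethylamino)pyridine, CH2Cl2) gives methyl 3,4-O-isopropylidene-5-O-[(3S)-3-methylpentanoyl]shikimate F2. Warming F2 in 80% aqueous AcOH at 40 °C removes the ketal, and the fallback comes back to the route at 7, at the cost of two extra steps.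

Step 3 (the proposed new step). On the cyclohexene half-chair the preference for O4 over O3 may be lower than on pyranosides, and amine base could erode the α-centre of 9 through a ketene. The fallback uses known stannylene-acetal chemistry and sets out from 7. Heating 7 with Bu2SnO in toluene (Dean–Stark) gives methyl 3,4-O-(dibutylstannylene)-5-O-[(3S)-3-methylpentanoyl]shikimate F3. This is acylated by 9 (made as in step 3) in toluene at 0 °C without any amine base, at the equatorial oxygen as is established for stannylene acetals of cis-diols. Aqueous KF work-up removes the tin, and the fallback comes back to the route at 10.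

Step 4 (acetylation next to a migratable ester). Under basic conditions the 4-ester of 10 can move to the free cis 3-OH before acetylation, giving the regioisomeric triester. The fallback reverses the order of the last two acylations so that 10 never appears, and sets out from 7. Treatment of 7 with trimethyl orthoacetate and catalytic pyridinium p-toluenesulfonate in CH2Cl2 gives the cyclic orthoester methyl 3,4-O-(1-methoxyethylidene)-5-O-[(3S)-3-methylpentanoyl]shikimate F4 (both epimers at the orthoester carbon). Opening F4 with 80% aqueous AcOH at rt, which by stereoelectronic control leaves the ester on the axial oxygen, gives methyl 3-O-acetyl-5-O-[(3S)-3-methylpentanoyl]shikimate F5. Acylation of the equatorial 4-OH of F5 with 9 and pyridine in CH2Cl2 at 0 °C comes back to the route at 11. This sequence bypasses step 3 as well and is a second, mechanistically independent back-up for it.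

**Further compounds**
F1 | step 2 | methyl 3,4-O-isopropylideneshikimate | O[C@@H]1CC(C(=O)OC)=C[C@@H](O2)[C@H]1OC2(C)C
F2 | step 2 | methyl 3,4-O-isopropylidene-5-O-[(3S)-3-methylpentanoyl]shikimate | CC[C@H](C)CC(=O)O[C@@H]1CC(C(=O)OC)=C[C@@H](O2)[C@H]1OC2(C)C
F3 | step 3 | methyl 3,4-O-(dibutylstannylene)-5-O-[(3S)-3-methylpentanoyl]shikimate | CC[C@H](C)CC(=O)O[C@@H]1CC(C(=O)OC)=C[C@@H](O2)[C@H]1O[Sn]2(CCCC)CCCC
F4 | step 4 | methyl 3,4-O-(1-methoxyethylidene)-5-O-[(3S)-3-methylpentanoyl]shikimate (mixture at the orthoester carbon) | CC[C@H](C)CC(=O)O[C@@H]1CC(C(=O)OC)=C[C@@H](O2)[C@H]1OC2(C)OC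
F5 | step 4 | methyl 3-O-acetyl-5-O-[(3S)-3-methylpentanoyl]shikimate | CC[C@H](C)CC(=O)O[C@@H]1CC(C(=O)OC)=C[C@@H](OC(C)=O)[C@H]1O
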